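## Retrosynthetic overview

1. The C3–CH2CO2H bond is cut to a cyclic peroxycarbenium ion (from methyl peroxyacetal 25) plus a ketene silyl acetal.
2. The C6–ethyl bond is cut the same way: a tertiary peroxycarbenium ion from bridged ozonide 22 plus Et2Zn; 22 comes from H2O2 and the masked 1,4-keto-aldehyde 20.
3. The C4 ethyl comes from asymmetric conjugate addition to enone acetal 18; 18 comes from oxidative dearomatisation of 2-alkylfuran 14, whose four ring carbons become C3–C6 and whose two α-carbons become the two peroxide-bearing carbons.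
4. The side chain comes from hex-1-ene by two Zr-catalysed carboaluminations and is joined to furan through 2-furyllithium.
5. Ring order: the furan is opened; the trioxolane and 1,2-dioxane rings of 22 form together; the trioxolane bridge is then opened, leaving the 1,2-dioxane.

Assumption: the SMILES is read as (3S,4S,6R) in the ring and (2S,4S) in the side chain, with CH2CO2H, the C4 ethyl and the C6 octyl chain all cis. The catalyst and ligand enantiomers called for below are the ones expected to give that series and should be confirmed on the first run.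

## Route

Step 1
Reactants: 1 hex-1-ene; 2 triethylaluminium; 3 bromoethene
Product: 6 (4S)-4-ethyloct-1-ene, via diethyl[(2S)-2-ethylhexyl]alane 4 (not isolated), via [(2S)-2-ethylhexyl]zinc triflate 5 (not isolated)
Conditions: Et3Al, (+)-(NMI)2ZrCl2 (5 mol%; the antipode of the catalyst that gives (R)-2-alkylalkanols), CH2Cl2, 0 °C to rt; evaporate; Zn(OTf)2 (1 equiv), DMF; Pd(DPEphos)Cl2 (3 mol%), DIBAL-H (6 mol%), vinyl bromide (4 equiv), rt to 50 °C; aq HCl
Reagents that add atoms: triethylaluminium CC[Al](CC)CC; bromoethene C=CBr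
Why: Zr-catalysed asymmetric carboalumination (ZACA) adds ethyl to C2 and Al to C1 under catalyst control (about 90% ee, sets the future side-chain C4 as S), and Al-to-Zn transmetalation followed by Pd-catalysed Negishi vinylation extends the primary alkyl metal without touching the stereocentre.

Step 2
Reactants: 6 (4S)-4-ethyloct-1-ene; 7 trimethylaluminium; 8 dioxygen
Product: 10 (2S,4S)-4-ethyl-2-methyloctan-1-ol, via [(2S,4S)-4-ethyl-2-methyloctyl]dimethylalane 9 (not isolated)
Conditions: Me3Al (2 equiv), (+)-(NMI)2ZrCl2 (5 mol%), MAO (cat.), CH2Cl2, 0 °C to rt; O2, 0 °C; aq NaOH; chromatography to remove the minor anti diastereomer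
Reagents that add atoms: trimethylaluminium C[Al](C)C; dioxygen O=O
Why: A second ZACA (methylalumination) sets C2 as S under catalyst control, with statistical amplification raising the ee of the syn isomer, and the C–Al bond is oxidised by O2 with retention; the minor diastereomer is separable at the alcohol stage.

Step 3
Reactants: 10 (2S,4S)-4-ethyl-2-methyloctan-1-ol; 11 furan
Product: 14 2-[(2S,4S)-4-ethyl-2-methyloctyl]furan, via (2S,4S)-4-ethyl-2-methyloctyl triflate 12 (not isolated), via 2-furyllithium 13 (not isolated)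
Conditions: Tf2O, 2,6-lutidine, CH2Cl2, −78 °C; cannulate into 2-furyllithium (furan, n-BuLi, THF, 0 °C; 3 equiv), −78 to 0 °C
Reagents that add atoms: furan c1ccoc1
Why: O-triflation followed by SN2 alkylation of α-lithiated furan joins the chain to the heteroaromatic; both stereocentres are remote from the reacting CH2 and are untouched.

Step 4
Reactants: 14 2-[(2S,4S)-4-ethyl-2-methyloctyl]furan; 15 methanol
Product: 18 (2E,6S,8S)-8-ethyl-1,1-dimethoxy-6-methyldodec-2-en-4-one, via 2,5-dimethoxy-2,5-dihydrofuran 16 (not isolated), via (Z)-enone acetal 17 (not isolated)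
Conditions: Br2 (1.0 equiv), MeOH, −45 °C, no base; warm to 0 °C, 2 h; NaHCO3; if Z isomer remains, I2 (2 mol%), CH2Cl2, rt
Reagents that add atoms: methanol CO
Why: Clauson-Kaas-type oxidative 2,5-dimethoxylation (Br2/MeOH 1,4-addition) breaks the furan aromaticity, and the HBr formed opens the cyclic bis-acetal to its thermodynamically preferred form (free conjugated ketone, aldehyde kept as dimethyl acetal) and isomerises Z to E; no stereocentre is formed or disturbed.

Step 5
Reactants: 18 (2E,6S,8S)-8-ethyl-1,1-dimethoxy-6-methyldodec-2-en-4-one; 19 ethylmagnesium bromide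
Product: 20 (2S,6S,8S)-2,8-diethyl-1,1-dimethoxy-6-methyldodecan-4-one
Conditions: EtMgBr (1.2 equiv), CuBr·SMe2 (5 mol%), JosiPhos SL-J001 (6 mol%, enantiomer giving 2S), t-BuOMe, −75 °C; sat. aq NH4Cl
Reagents that add atoms: ethylmagnesium bromide CC[Mg]Br
Why: Cu/JosiPhos-catalysed asymmetric conjugate addition of a Grignard reagent to an acyclic E-enone (Feringa conditions) puts ethyl on the only electrophilic β-carbon (the aldehyde end is masked), and the ligand fixes the new centre as 2S (future C4) independently of the remote side-chain centres.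

Step 6
Reactants: 20 (2S,6S,8S)-2,8-diethyl-1,1-dimethoxy-6-methyldodecan-4-one; 21 hydrogen peroxide
Product: 22 (5S)-5-ethyl-1-[(2S,4S)-4-ethyl-2-methyloctyl]-2,3,7-trioxabicyclo[2.2.1]heptane (exo/endo-ethyl mixture)
Conditions: ethereal H2O2 (1.3 equiv), BF3·OEt2 (20 mol%) or phosphomolybdic acid (5 mol%), Et2O, 0 °C to rt, MgSO4
Reagents that add atoms: hydrogen peroxide OO
Why: Acid-catalysed peroxyketalisation and transacetalisation of a masked 1,4-dicarbonyl compound with H2O2 (the ozone-free Criegee/Terent'ev route to bridged ozonides) ties the ketone carbon and the acetal carbon together through O–O and through O with loss of two MeOH; the bridgehead centres are temporary and the ethyl-bearing centre is not involved.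

Step 7
Reactants: 22 bridged ozonide; 23 diethylzinc; 15 methanol
Product: 25 (4S,6R)-4,6-diethyl-6-[(2S,4S)-4-ethyl-2-methyloctyl]-3-methoxy-1,2-dioxane (anomer mixture at C3), via 3-(trimethylsilyloxy)-1,2-dioxane 24 (not isolated)
Conditions: Et2Zn (2.5 equiv), TMSOTf (1.2 equiv), CH2Cl2, −78 °C; then MeOH, PPTS (cat.), −78 °C to rt
Reagents that add atoms: diethylzinc CC[Zn]CC; methanol CO
Why: Proposed new method: TMSOTf silylates the ether bridge oxygen and ionises the tertiary C–O bond to a six-membered peroxycarbenium ion, which Et2Zn ethylates by axial attack through a chair-like transition state, trans to the pseudo-equatorial C4 ethyl (1,3-trans, giving 6R with the octyl chain equatorial); the closest known reactions are Lewis-acid substitutions of ozonides and cyclic peroxyketals by allylsilanes and silyl enol ethers (Dussault) and dialkylzinc alkylation of cyclic oxocarbenium ions with a peroxide intact (C-10 alkylation of artemisinin derivatives), and MeOH/PPTS then converts the anomeric silyl ether into the methyl peroxyacetal.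

Step 8
Reactants: 25 (4S,6R)-3-methoxy-1,2-dioxane; 26 ketene bis(trimethylsilyl) acetal
Product: 28 2-[(3S,4S,6R)-4,6-diethyl-6-[(2S,4S)-4-ethyl-2-methyloctyl]-1,2-dioxan-3-yl]acetic acid, via trimethylsilyl ester 27 (not isolated)
Conditions: 26 (3 equiv), TMSOTf (1.1 equiv), CH2Cl2, −78 to −40 °C; pH 4 aqueous buffer
Reagents that add atoms: ketene bis(trimethylsilyl) acetal C=C(O[Si](C)(C)C)O[Si](C)(C)C
Why: Mukaiyama-type addition of a silyl ketene acetal to a cyclic peroxycarbenium ion (Dussault-type substitution of a 3-alkoxy-1,2-dioxane) proceeds by axial attack on the half-chair that keeps the C4 ethyl and the C6 octyl chain equatorial (the other half-chair is syn-diaxial), so CH2CO2 enters cis to the C4 ethyl (3S); the silyl ester hydrolyses on work-up, avoiding a basic step that could open the β-peroxy acid by retro-oxa-Michael.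

## Compound list

1 | hex-1-ene | C=CCCCC | starting material
2 | triethylaluminium | CC[Al](CC)CC | starting material
3 | bromoethene | C=CBr | starting material
4 | diethyl[(2S)-2-ethylhexyl]alane | CCCC[C@H](CC)C[Al](CC)CC | intermediate (not isolated)
5 | [(2S)-2-ethylhexyl]zinc triflate | CCCC[C@H](CC)C[Zn]OS(=O)(=O)C(F)(F)F | intermediate (not isolated)
6 | (4S)-4-ethyloct-1-ene | CCCC[C@H](CC)CC=C | intermediate
7 | trimethylaluminium | C[Al](C)C | starting material
8 | dioxygen | O=O | starting material
9 | [(2S,4S)-4-ethyl-2-methyloctyl]dimethylalane | CCCC[C@H](CC)C[C@H](C)C[Al](C)C | intermediate (not isolated)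
10 | (2S,4S)-4-ethyl-2-methyloctan-1-ol | CCCC[C@H](CC)C[C@H](C)CO | intermediate
11 | furan | c1ccoc1 | starting material
12 | (2S,4S)-4-ethyl-2-methyloctyl trifluoromethanesulfonate | CCCC[C@H](CC)C[C@H](C)COS(=O)(=O)C(F)(F)F | intermediate (not isolated)
13 | 2-furyllithium | [Li]c1ccco1 | intermediate (not isolated)
14 | 2-[(2S,4S)-4-ethyl-2-methyloctyl]furan | CCCC[C@H](CC)C[C@H](C)Cc1ccco1 | intermediate
15 | methanol | CO | starting material
16 | 2-[(2S,4S)-4-ethyl-2-methyloctyl]-2,5-dimethoxy-2,5-dihydrofuran (C2/C5 mixture) | CCCC[C@H](CC)C[C@H](C)CC1(OC)C=CC(OC)O1 | intermediate (not isolated)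
17 | (2Z,6S,8S)-8-ethyl-1,1-dimethoxy-6-methyldodec-2-en-4-one | CCCC[C@H](CC)C[C@H](C)CC(=O)/C=C\C(OC)OC | intermediate (not isolated)
18 | (2E,6S,8S)-8-ethyl-1,1-dimethoxy-6-methyldodec-2-en-4-one | CCCC[C@H](CC)C[C@H](C)CC(=O)/C=C/C(OC)OC | intermediate
19 | ethylmagnesium bromide | CC[Mg]Br | starting material
20 | (2S,6S,8S)-2,8-diethyl-1,1-dimethoxy-6-methyldodecan-4-one | CCCC[C@H](CC)C[C@H](C)CC(=O)C[C@H](CC)C(OC)OC | intermediate
21 | hydrogen peroxide | OO | starting material
22 | (5S)-5-ethyl-1-[(2S,4S)-4-ethyl-2-methyloctyl]-2,3,7-trioxabicyclo[2.2.1]heptane (exo/endo mixture) | CCCC[C@H](CC)C[C@H](C)CC12C[C@H](CC)C(OO1)O2 | intermediate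
23 | diethylzinc | CC[Zn]CC | starting material
24 | (4S,6R)-4,6-diethyl-6-[(2S,4S)-4-ethyl-2-methyloctyl]-3-(trimethylsilyloxy)-1,2-dioxane (C3 mixture) | CCCC[C@H](CC)C[C@H](C)C[C@]1(CC)C[C@H](CC)C(O[Si](C)(C)C)OO1 | intermediate (not isolated)
25 | (4S,6R)-4,6-diethyl-6-[(2S,4S)-4-ethyl-2-methyloctyl]-3-methoxy-1,2-dioxane (C3 mixture) | CCCC[C@H](CC)C[C@H](C)C[C@]1(CC)C[C@H](CC)C(OC)OO1 | intermediate
26 | ketene bis(trimethylsilyl) acetal (known reagent; otherwise made from trimethylsilyl acetate, LDA, TMSCl just before use) | C=C(O[Si](C)(C)C)O[Si](C)(C)C | starting material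
27 | trimethylsilyl 2-[(3S,4S,6R)-4,6-diethyl-6-[(2S,4S)-4-ethyl-2-methyloctyl]-1,2-dioxan-3-yl]acetate | CCCC[C@H](CC)C[C@H](C)C[C@]1(CC)C[C@H](CC)[C@H](CC(=O)O[Si](C)(C)C)OO1 | intermediate (not isolated)
28 | 2-[(3S,4S,6R)-4,6-diethyl-6-[(2S,4S)-4-ethyl-2-methyloctyl]-1,2-dioxan-3-yl]acetic acid | CCCC[C@H](CC)C[C@H](C)C[C@]1(CC)C[C@H](CC)[C@H](CC(=O)O)OO1 | target

## Step count and risk

Total steps: 8. Longest linear sequence: 8 (fully linear from hex-1-ene; furan enters at step 3).

The three steps most likely to fail: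

**Step 7 (ethylation of the tertiary peroxycarbenium ion).** Alkylzinc transfer to a peroxycarbenium ion has no direct precedent; the ion may instead fragment (Criegee/Hock type) or Et2Zn may be too weak a nucleophile. The fallback gives up cation chemistry at C6 and builds the quaternary peroxide by radical hydroperoxidation, at the cost of C6 stereocontrol. It sets out from 20 and bypasses steps 6 and 7. Wittig ethylidenation (Ph3P=CHCH3, THF) gives (2S,6S,8S)-2,8-diethyl-4-ethylidene-1,1-dimethoxy-6-methyldodecane F1 as an E/Z mixture. Mukaiyama–Isayama hydroperoxysilylation (Co(thd)2, O2, Et3SiH) then gives the tertiary triethylsilyl peroxide (2S,6S,8S)-2,4,8-triethyl-1,1-dimethoxy-6-methyl-4-(triethylsilylperoxy)dodecane F2 as about 1:1 epimers at the new centre. TsOH in MeOH removes the silyl group and closes the hydroperoxide onto the acetal to give 25 together with its C6 epimer (4S,6S)-4,6-diethyl-6-[(2S,4S)-4-ethyl-2-methyloctyl]-3-methoxy-1,2-dioxane F3, which is removed by chromatography. The route is rejoined at 25.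

**Step 6 (bridged ozonide from the keto acetal and H2O2).** The acid may epimerise the centre next to the acetal, or give gem-dihydroperoxides and oligomeric peroxides instead of the bicycle. The fallback takes the peroxide oxygens from ozone rather than H2O2. It sets out from 20: Wittig methylenation (Ph3P=CH2) gives (2S,6S,8S)-2,8-diethyl-1,1-dimethoxy-6-methyl-4-methylidenedodecane F4. Ozonolysis in MeOH/CH2Cl2 at −78 °C traps the ketone oxide as the α-methoxy hydroperoxide, and catalytic TsOH closes it onto the acetal to give (4S)-4-ethyl-6-[(2S,4S)-4-ethyl-2-methyloctyl]-3,6-dimethoxy-1,2-dioxane F5. Under the step 7 conditions the C6 ketal methoxy group of F5 ionises in place of the ozonide bridge, and the route is rejoined at 25.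

**Step 8 (acetate unit at C3).** The peroxyacetal may ionise sluggishly, the C3 cation may lose the C4 proton, or the cis selectivity may be lower than predicted.

Further compounds
F1 | step 7 | (2S,6S,8S)-2,8-diethyl-4-ethylidene-1,1-dimethoxy-6-methyldodecane | CCCC[C@H](CC)C[C@H](C)CC(=CC)C[C@H](CC)C(OC)OC
F2 | step 7 | (2S,6S,8S)-2,4,8-triethyl-1,1-dimethoxy-6-methyl-4-(triethylsilylperoxy)dodecane | CCCC[C@H](CC)C[C@H](C)CC(CC)(OO[Si](CC)(CC)CC)C[C@H](CC)C(OC)OC
F3 | step 7 | (4S,6S)-4,6-diethyl-6-[(2S,4S)-4-ethyl-2-methyloctyl]-3-methoxy-1,2-dioxane | CCCC[C@H](CC)C[C@H](C)C[C@@]1(CC)C[C@H](CC)C(OC)OO1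
F4 | step 6 | (2S,6S,8S)-2,8-diethyl-1,1-dimethoxy-6-methyl-4-methylidenedodecane | CCCC[C@H](CC)C[C@H](C)CC(=C)C[C@H](CC)C(OC)OC
F5 | step 6 | (4S)-4-ethyl-6-[(2S,4S)-4-ethyl-2-methyloctyl]-3,6-dimethoxy-1,2-dioxane | CCCC[C@H](CC)C[C@H](C)CC1(OC)C[C@H](CC)C(OC)OO1
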